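**Strategy.** Numbering: C1 acetoxy-bearing carbon, C2/C6 aryl carbons, C5 ring-fusion CH, O3–C4 and O7–C8 the OCH2 units. The oxolane O7–C8–C1–C5–C6 is cut at O7–C8 and at the fusion bond C1–C5. With C2 as a ketone and C4–O3 as an oxirane on C5 this ring has alternating polarity, O7(−), C8(+), C1(−), C5(+). The key step is a base-triggered [3+2] annulation: the alkoxide of an anti aryl(oxiranyl)methanol adds to the CH2 terminus of a 2-benzyloxy aryl vinyl ketone (O7–C8) and the resulting enolate opens the oxirane at C5 (C1–C5), setting C1 and C5 and freeing the C4 alkoxide that later closes the second ring onto C2.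

Key step: step 5

Remark (assumption): 1 and 4 are taken as catalogue compounds; each is otherwise one MOMCl step from vanillin or 4-bromo-2-methoxyphenol.
Remark (assumption): hydroxy ketone 12 is drawn open-chain; a ring-closed hemiketal tautomer would react in step 6 through the same open form.

Step 1
Reactants: 1 3-methoxy-4-(methoxymethoxy)benzaldehyde
Product: 2 rac-1-[3-methoxy-4-(methoxymethoxy)phenyl]prop-2-en-1-ol
Conditions: CH2=CHMgBr, THF, 0 °C; aq NH4Cl
Reagents that add atoms: vinylmagnesium bromide, C=C[Mg]Br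
Why: Grignard 1,2-addition to the aryl aldehyde gives the racemic secondary allylic alcohol, and no stereocontrol is needed because step 2 resolves it.

Step 2
Reactants: 2 rac-1-[3-methoxy-4-(methoxymethoxy)phenyl]prop-2-en-1-ol
Product: 3 (R)-[3-methoxy-4-(methoxymethoxy)phenyl][(2S)-oxiran-2-yl]methanol
Conditions: Ti(OiPr)4 (cat.), D-(−)-diisopropyl tartrate, t-BuOOH (0.55 equiv), 4 Å MS, CH2Cl2, −20 °C
Reagents that add atoms: tert-butyl hydroperoxide, CC(C)(C)OO
Why: Sharpless asymmetric epoxidation run as a kinetic resolution: with the D-(−)-tartrate the (S)-enantiomer of 2 should be epoxidised fast and erythro (anti), which fixes the carbinol centre (R descriptor in 3) and the (2S)-oxirane centre, while (R)-2 stays behind and is separated.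

Step 3
Reactants: 4 4-bromo-2-methoxy-1-(methoxymethoxy)benzene; 5 2-(benzyloxy)-N-methoxy-N-methylacetamide
Product: 7 2-(benzyloxy)-1-[3-methoxy-4-(methoxymethoxy)phenyl]ethan-1-one, via aryllithium 6 (not isolated)
Conditions: n-BuLi, THF, −78 °C; then 5, −78 to 0 °C; aq NH4Cl
Reagents that add atoms: none
Why: Bromine–lithium exchange followed by Weinreb ketone synthesis, in which the chelated tetrahedral adduct survives until the quench, so the aryl ketone should form without over-addition.

Step 4
Reactants: 7 2-(benzyloxy)-1-[3-methoxy-4-(methoxymethoxy)phenyl]ethan-1-one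
Product: 8 2-(benzyloxy)-1-[3-methoxy-4-(methoxymethoxy)phenyl]prop-2-en-1-one
Conditions: (CH2O)n, i-Pr2NH·CF3CO2H, THF, 65 °C
Reagents that add atoms: formaldehyde (as paraformaldehyde), C=O
Why: Mannich-type α-methylenation: aminomethylation of the activated α-CH2 by the iminium ion and β-elimination of the amine should give the 2-alkoxy enone.

Step 5
Reactants: 3 (R)-[3-methoxy-4-(methoxymethoxy)phenyl][(2S)-oxiran-2-yl]methanol; 8 2-(benzyloxy)-1-[3-methoxy-4-(methoxymethoxy)phenyl]prop-2-en-1-one
Product: 12 [(3S,4R,5S)-3-(benzyloxy)-4-(hydroxymethyl)-5-[3-methoxy-4-(methoxymethoxy)phenyl]oxolan-3-yl][3-methoxy-4-(methoxymethoxy)phenyl]methanone, via potassium alkoxide 9 (not isolated), via potassium enolate 10 (not isolated), via keto alkoxide 11 (not isolated)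
Conditions: KN(SiMe3)2 (0.95 equiv), THF, −78 °C; 8 added slowly, −78 to 0 °C; aq NH4Cl
Reagents that add atoms: none
Why: Proposed new method: the potassium alkoxide 9 adds in conjugate fashion to the CH2 terminus of enone 8 (O7–C8) and the α-benzyloxy enolate 10 then attacks the oxirane carbon C5 from the rear (C1–C5), freeing the C4 alkoxide 11; retro-oxa-Michael of 10 only returns 9 and 8, so the β-alkoxy enolate has no destructive elimination path. The closest known reaction types are the Michael-initiated ring closure, the Stork intramolecular alkylation of enolates by epoxides, and the palladium-catalysed [3+2] annulation of vinyl oxiranes with Michael acceptors, which uses the same O(−)/C(+) pairing. The oxolane closes in the 5-exo-tet mode by attack on the proximal oxirane carbon, whereas 6-endo attack on the oxirane CH2 would give an oxane. C6 is carried over from 3 unchanged, C5 is set by inversion at the (2S)-oxirane carbon, which places the C6 aryl group and the C5 CH2O arm trans, and the quaternary C1 is set in the ring closure, where a potassium ion bridging the enolate oxygen and the oxirane oxygen should hold the aroyl group on the side of the departing CH2–O, cis to C4. The step needs this cis selectivity at C1, exo over endo opening, and conjugate addition faster than Payne rearrangement of 9 or enolate addition to a second molecule of 8; low temperature, a slight deficit of base, slow addition of 8 and the K+ template are meant to secure them.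

Step 6
Reactants: 12 the hydroxy ketone from step 5
Product: 13 [(3S,4R,5S)-3-(benzyloxy)-4-(hydroxymethyl)-5-[3-methoxy-4-(methoxymethoxy)phenyl]oxolan-3-yl][3-methoxy-4-(methoxymethoxy)phenyl]methanol (both epimers at the new carbinol carbon)
Conditions: NaBH4, MeOH, 0 °C
Reagents that add atoms: none
Why: Borohydride reduction of the aryl ketone; the new carbinol centre is left uncontrolled because step 7 ionises it.

Step 7
Reactants: 13 the diol from step 6
Product: 14 (1S,2R,5R,6S)-1-(benzyloxy)-2,6-bis[3-methoxy-4-(methoxymethoxy)phenyl]-3,7-dioxabicyclo[3.3.0]octane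
Conditions: camphorsulfonic acid (cat.), 4 Å MS, CH2Cl2, 0 °C
Reagents that add atoms: none
Why: Acid-catalysed SN1 cyclodehydration: the p-alkoxybenzylic cation at C2 should be captured by the C4 hydroxyl in a 5-exo closure, with the aryl group settling on the convex face (cis to the C1 oxygen) of the forming cis-fused bicycle, so both carbinol epimers should converge on one C2 configuration.

Step 8
Reactants: 14 the benzyl ether from step 7
Product: 15 (1S,2R,5R,6S)-2,6-bis[3-methoxy-4-(methoxymethoxy)phenyl]-3,7-dioxabicyclo[3.3.0]octan-1-ol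
Conditions: H2 (1 atm), Pd(OH)2 on carbon, EtOAc–EtOH, rt
Reagents that add atoms: none
Why: Hydrogenolysis of the tertiary benzyl ether; with both phenols still capped as MOM ethers the ring benzylic C–O bonds are non-phenolic and should resist cleavage under neutral conditions.

Step 9
Reactants: 15 the tertiary alcohol from step 8
Product: 16 (1S,2R,5R,6S)-2,6-bis[3-methoxy-4-(methoxymethoxy)phenyl]-3,7-dioxabicyclo[3.3.0]octan-1-yl acetate
Conditions: Ac2O, DMAP, Et3N, CH2Cl2, 40 °C
Reagents that add atoms: acetic anhydride, CC(=O)OC(C)=O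
Why: DMAP-catalysed acylation (Steglich-type acyl transfer through the N-acetylpyridinium ion) of the hindered tertiary alcohol, the only free hydroxyl in 15.

Step 10
Reactants: 16 the bis-MOM acetate from step 9
Product: 18 1-acetoxypinoresinol, (1S,2R,5R,6S)-2,6-bis(4-hydroxy-3-methoxyphenyl)-3,7-dioxabicyclo[3.3.0]octan-1-yl acetate, via bis(trimethylsilyl) ether 17 (not isolated)
Conditions: Me3SiOTf, 2,2′-bipyridyl, CH2Cl2, 0 °C to rt; then H2O
Reagents that add atoms: none
Why: Silyl triflate–bipyridyl cleavage of the two aryl MOM acetals to aryl silyl ethers, hydrolysed on aqueous work-up; the buffered, non-protic medium should leave the tertiary acetate and the acid-labile benzylic ethers untouched.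

**Compound list**

1 | 3-methoxy-4-(methoxymethoxy)benzaldehyde | COCOc1ccc(C=O)cc1OC | starting material
2 | rac-1-[3-methoxy-4-(methoxymethoxy)phenyl]prop-2-en-1-ol | C=CC(O)c1ccc(OCOC)c(OC)c1 | intermediate
3 | (R)-[3-methoxy-4-(methoxymethoxy)phenyl][(2S)-oxiran-2-yl]methanol | O[C@H](c1ccc(OCOC)c(OC)c1)[C@@H]1CO1 | intermediate
4 | 4-bromo-2-methoxy-1-(methoxymethoxy)benzene | COCOc1ccc(Br)cc1OC | starting material
5 | 2-(benzyloxy)-N-methoxy-N-methylacetamide | CON(C)C(=O)COCc1ccccc1 | starting material
6 | [3-methoxy-4-(methoxymethoxy)phenyl]lithium, formed in the flask | [Li]c1ccc(OCOC)c(OC)c1 | intermediate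
7 | 2-(benzyloxy)-1-[3-methoxy-4-(methoxymethoxy)phenyl]ethan-1-one | O=C(COCc1ccccc1)c1ccc(OCOC)c(OC)c1 | intermediate
8 | 2-(benzyloxy)-1-[3-methoxy-4-(methoxymethoxy)phenyl]prop-2-en-1-one | C=C(OCc1ccccc1)C(=O)c1ccc(OCOC)c(OC)c1 | intermediate
9 | potassium alkoxide of 3, formed in the flask | [K+].[O-][C@H](c1ccc(OCOC)c(OC)c1)[C@@H]1CO1 | intermediate
10 | potassium enolate of the oxa-Michael adduct of 9 and 8, formed in the flask | [K+].[O-]C(=C(OCc1ccccc1)CO[C@H](c1ccc(OCOC)c(OC)c1)[C@@H]1CO1)c1ccc(OCOC)c(OC)c1 | intermediate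
11 | potassium alkoxide of 12 (at the CH2O arm), formed in the flask | COCOc1ccc(cc1OC)[C@H]2OC[C@](OCc3ccccc3)(C(=O)c3ccc(OCOC)c(OC)c3)[C@@H]2C[O-].[K+] | intermediate
12 | [(3S,4R,5S)-3-(benzyloxy)-4-(hydroxymethyl)-5-[3-methoxy-4-(methoxymethoxy)phenyl]oxolan-3-yl][3-methoxy-4-(methoxymethoxy)phenyl]methanone | COCOc1ccc(cc1OC)[C@H]2OC[C@](OCc3ccccc3)(C(=O)c3ccc(OCOC)c(OC)c3)[C@@H]2CO | intermediate
13 | [(3S,4R,5S)-3-(benzyloxy)-4-(hydroxymethyl)-5-[3-methoxy-4-(methoxymethoxy)phenyl]oxolan-3-yl][3-methoxy-4-(methoxymethoxy)phenyl]methanol, both carbinol epimers | COCOc1ccc(cc1OC)[C@H]2OC[C@](OCc3ccccc3)(C(O)c3ccc(OCOC)c(OC)c3)[C@@H]2CO | intermediate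
14 | (1S,2R,5R,6S)-1-(benzyloxy)-2,6-bis[3-methoxy-4-(methoxymethoxy)phenyl]-3,7-dioxabicyclo[3.3.0]octane | COCOc1ccc(cc1OC)[C@H]2OC[C@]3(OCc4ccccc4)[C@@H](c4ccc(OCOC)c(OC)c4)OC[C@H]23 | intermediate
15 | (1S,2R,5R,6S)-2,6-bis[3-methoxy-4-(methoxymethoxy)phenyl]-3,7-dioxabicyclo[3.3.0]octan-1-ol | COCOc1ccc(cc1OC)[C@H]2OC[C@]3(O)[C@@H](c4ccc(OCOC)c(OC)c4)OC[C@H]23 | intermediate
16 | (1S,2R,5R,6S)-2,6-bis[3-methoxy-4-(methoxymethoxy)phenyl]-3,7-dioxabicyclo[3.3.0]octan-1-yl acetate | COCOc1ccc(cc1OC)[C@H]2OC[C@]3(OC(C)=O)[C@@H](c4ccc(OCOC)c(OC)c4)OC[C@H]23 | intermediate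
17 | bis(trimethylsilyl) ether of 18, formed in the flask | C[Si](C)(C)Oc1ccc(cc1OC)[C@H]2OC[C@]3(OC(C)=O)[C@@H](c4ccc(O[Si](C)(C)C)c(OC)c4)OC[C@H]23 | intermediate
18 | 1-acetoxypinoresinol, (1S,2R,5R,6S)-2,6-bis(4-hydroxy-3-methoxyphenyl)-3,7-dioxabicyclo[3.3.0]octan-1-yl acetate | COc1cc([C@H]2OC[C@]3(OC(C)=O)[C@@H](c4ccc(O)c(OC)c4)OC[C@H]23)ccc1O | target

**Totals.** Total step count: 10. Longest linear sequence: 8 steps (steps 1, 2, 5–10; the branch through steps 3 and 4 is equally long).

**Steps most likely to fail**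

Step 5 (proposed new method). The cascade may fail through Payne rearrangement of the epoxy alkoxide before conjugate addition, through consumption of the enone by enolate oligomerisation, through 6-endo opening, or through ring closure with the aroyl group trans to the CH2O arm. The fallback uses known chemistry, sets out from 3 and 8 and comes back at 12, and separates the two bond formations. A PMe3-catalysed oxa-Michael addition of 3 to 8 (THF, rt, no stoichiometric alkoxide) should give 2-(benzyloxy)-3-{(R)-[3-methoxy-4-(methoxymethoxy)phenyl][(2S)-oxiran-2-yl]methoxy}-1-[3-methoxy-4-(methoxymethoxy)phenyl]propan-1-one F1 as a mixture at the α-carbon. Its enolate is then generated alone with KN(SiMe3)2 in toluene (−78 to 0 °C) for a Stork-type intramolecular alkylation by the oxirane, passing through 10 and 11 to 12. Counter-ion, concentration and temperature can then be tuned without the competing intermolecular events.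

Step 7. The benzylic cation may undergo a 1,2-shift toward the benzyloxy-bearing carbon, be captured from the concave face, or the acid may epimerise C6. The fallback sets out from 12 and comes back at 14 without a cation. Reduction of 12 with LiBH(s-Bu)3 (THF, −78 °C) should follow the polar Felkin–Anh model (benzyloxy group anti to hydride) and give (R)-[(3S,4R,5S)-3-(benzyloxy)-4-(hydroxymethyl)-5-[3-methoxy-4-(methoxymethoxy)phenyl]oxolan-3-yl][3-methoxy-4-(methoxymethoxy)phenyl]methanol F2. Selective sulfonylation of its primary hydroxyl (TsCl, pyridine, 0 °C) should give the primary 4-methylbenzenesulfonate of F2 F3. NaH in THF then closes the second oxolane by Williamson displacement with retention at C2, giving 14.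

Step 4. The 2-alkoxy enone may polymerise or take up the amine in conjugate fashion during methylenation and isolation. The fallback sets out from 7 and comes back at 8, storing the acceptor as a stable salt. Aminomethylation of 7 with dimethylmethylideneammonium iodide (MeCN, 60 °C) should give the Mannich base 2-(benzyloxy)-3-(dimethylamino)-1-[3-methoxy-4-(methoxymethoxy)phenyl]propan-1-one F4. MeI converts it into 2-(benzyloxy)-3-[3-methoxy-4-(methoxymethoxy)phenyl]-N,N,N-trimethyl-3-oxopropan-1-aminium iodide F5. Brief treatment of F5 with aq NaHCO3 in CH2Cl2 releases 8 by β-elimination, and the dried solution is used directly in step 5.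

Further compounds
F1 | step 5 | 2-(benzyloxy)-3-{(R)-[3-methoxy-4-(methoxymethoxy)phenyl][(2S)-oxiran-2-yl]methoxy}-1-[3-methoxy-4-(methoxymethoxy)phenyl]propan-1-one | O=C(C(OCc1ccccc1)CO[C@H](c1ccc(OCOC)c(OC)c1)[C@@H]1CO1)c1ccc(OCOC)c(OC)c1
F2 | step 7 | (R)-[(3S,4R,5S)-3-(benzyloxy)-4-(hydroxymethyl)-5-[3-methoxy-4-(methoxymethoxy)phenyl]oxolan-3-yl][3-methoxy-4-(methoxymethoxy)phenyl]methanol | COCOc1ccc(cc1OC)[C@H]2OC[C@](OCc3ccccc3)([C@H](O)c3ccc(OCOC)c(OC)c3)[C@@H]2CO
F3 | step 7 | primary 4-methylbenzenesulfonate of F2 | COCOc1ccc(cc1OC)[C@H]2OC[C@](OCc3ccccc3)([C@H](O)c3ccc(OCOC)c(OC)c3)[C@@H]2COS(=O)(=O)c3ccc(C)cc3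
F4 | step 4 | 2-(benzyloxy)-3-(dimethylamino)-1-[3-methoxy-4-(methoxymethoxy)phenyl]propan-1-one | CN(C)CC(OCc1ccccc1)C(=O)c1ccc(OCOC)c(OC)c1
F5 | step 4 | 2-(benzyloxy)-3-[3-methoxy-4-(methoxymethoxy)phenyl]-N,N,N-trimethyl-3-oxopropan-1-aminium iodide | C[N+](C)(C)CC(OCc1ccccc1)C(=O)c1ccc(OCOC)c(OC)c1.[I-]
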